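**Assumption:** squamatic acid has no stereocentres (it is achiral), so there is no enantiomer to control; the route only has to deliver the correct constitution.

## Retrosynthetic overview

1. Squamatic acid (11) comes from its dibenzyl ester 10 by one global hydrogenolysis.
2. Ring A of 10 is built last, directly onto the depside carbonyl: a [4+2] benzannulation between B-ring aryl but-2-ynoate 5 and push–pull silyl diene 9 (the proposed new step).
3. Dienophile 5 comes from benzyl β-orsellinate 3 and but-2-ynoic acid 4; 3 comes from 2,5-dimethylresorcinol 1 by carboxylation and benzylation.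
4. Diene 9 comes from dibenzyl malonate 6 by C-acetylation, O-methylation and γ-deprotonation/O-silylation.
5. Ring order: ring B is bought preformed; ring A is formed in the key step.

## Route

**Step 1**
Reactants: 1, 2,5-dimethylresorcinol (2,5-dimethylbenzene-1,3-diol)
Product: 2, 2,4-dihydroxy-3,6-dimethylbenzoic acid (β-orsellinic acid)
Conditions: KHCO3 (5 equiv), CO2 (5 bar), glycerol, 120 °C; then cold 2 M HCl
Reagents that add atoms: carbon dioxide, O=C=O
Why: Kolbe–Schmitt carboxylation of an electron-rich resorcinol; the only two free positions (C4/C6) are symmetry-equivalent, so a single regioisomer forms.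

**Step 2**
Reactants: 2, 2,4-dihydroxy-3,6-dimethylbenzoic acid
Product: 3, benzyl 2,4-dihydroxy-3,6-dimethylbenzoate
Conditions: BnBr (1.05 equiv), KHCO3, DMF, rt
Reagents that add atoms: benzyl bromide, BrCc1ccccc1
Why: SN2 O-alkylation of the carboxylate; bicarbonate does not ionise the phenols appreciably, so only the acid is benzylated.

**Step 3**
Reactants: 3, benzyl 2,4-dihydroxy-3,6-dimethylbenzoate; 4, but-2-ynoic acid
Product: 5, benzyl 4-(but-2-ynoyloxy)-2-hydroxy-3,6-dimethylbenzoate
Conditions: DCC (1.1 equiv), DMAP (5 mol%), CH2Cl2, 0 °C → rt
Reagents that add atoms: none (4 is a listed reactant)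
Why: Steglich esterification; the 4-OH reacts selectively because the 2-OH is hydrogen-bonded to the ester carbonyl and flanked by two substituents.

**Step 4**
Reactants: 6, dibenzyl malonate
Product: 7, dibenzyl 2-acetylmalonate
Conditions: MgCl2, Et3N, AcCl, MeCN, 0 °C → rt
Reagents that add atoms: acetyl chloride, CC(Cl)=O
Why: Rathke-type C-acylation of the chelated magnesium malonate enolate, which stops cleanly at the mono-acyl product.

**Step 5**
Reactants: 7, dibenzyl 2-acetylmalonate
Product: 8, dibenzyl 2-(1-methoxyethylidene)malonate
Conditions: TMSCHN2, PhMe/MeOH 4:1, 0 °C → rt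
Reagents that add atoms: trimethylsilyldiazomethane, C[Si](C)(C)C=[N+]=[N-] (supplies the OCH3 carbon)
Why: O-methylation of a strongly acidic, fully enolised tricarbonyl by a diazoalkane gives the enol methyl ether; no E/Z issue arises because the two esters are identical.

**Step 6**
Reactants: 8, dibenzyl 2-(1-methoxyethylidene)malonate
Product: 9, benzyl 2-[benzyloxy(trimethylsilyloxy)methylidene]-3-methoxybut-3-enoate, i.e. CH2=C(OMe)–C(CO2Bn)=C(OBn)(OTMS); E/Z mixture, inconsequential; used crude
Conditions: LDA (1.1 equiv), THF, −78 °C; TMSCl, −78 → 0 °C; pentane filtration under Ar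
Reagents that add atoms: chlorotrimethylsilane, C[Si](C)(C)Cl
Why: Kinetic γ-deprotonation of an alkylidene malonate followed by O-silylation of the dienolate, the standard way Brassard-type vinylketene silyl acetals are made.

**Step 7 (key step)**
Reactants: 5, benzyl 4-(but-2-ynoyloxy)-2-hydroxy-3,6-dimethylbenzoate; 9, silyl diene (2.5 equiv)
Product: 10, dibenzyl squamatate: benzyl 3-{[4-(benzyloxycarbonyl)-3-hydroxy-2,5-dimethylphenoxy]carbonyl}-2-hydroxy-6-methoxy-4-methylbenzoate
Conditions: BSA (1.2 equiv), PhMe, 60 °C; then 9, 120 °C, sealed tube; then 1 M HCl, THF, rt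
Reagents that add atoms: none (BSA, CC(=N[Si](C)(C)C)O[Si](C)(C)C, only masks the B-ring OH transiently; all TMS groups and one BnO are lost)
Why: Proposed new method: a normal-demand Diels–Alder benzannulation in which the CH2 terminus of the 1,1,3-trioxygenated diene (activated by the 3-OMe and, vinylogously, by the ketene acetal) bonds to the electrophilic β-carbon (C–CH3) of the aryl ynoate and the ketene-acetal carbon bonds to the α-carbon, after which the bis-allylic silyl benzyl ketal cycloadduct aromatises by 1,4-loss of BnOH and the ArO–TMS is hydrolysed, so ring A, the aryl–C(=O) depside bond and the full OH/CO2Bn/OMe/H/CH3 pattern are set in one operation; the closest known reaction type is the Brassard/Chan-diene plus acetylenic-ester cycloaddition–aromatisation to salicylates, not yet shown for a 2-alkoxycarbonyl push–pull diene or for an ynoate whose ester group is the depside partner.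

**Step 8**
Reactants: 10, dibenzyl squamatate
Product: 11, squamatic acid
Conditions: H2 (1 atm), 10% Pd/C, EtOAc, rt; filter, evaporate below 30 °C
Reagents that add atoms: none
Why: Hydrogenolysis of both benzyl esters (and of any 2-O-benzyl ether formed in step 7 by loss of TMSOH instead of BnOH, which converges here) leaves the depside aryl ester, the aryl methyl ether and the phenols untouched.

## Compound list

1 | 2,5-dimethylresorcinol | Cc1cc(O)c(C)c(O)c1 | starting material
2 | 2,4-dihydroxy-3,6-dimethylbenzoic acid | Cc1cc(O)c(C)c(O)c1C(=O)O | intermediate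
3 | benzyl 2,4-dihydroxy-3,6-dimethylbenzoate | Cc1cc(O)c(C)c(O)c1C(=O)OCc1ccccc1 | intermediate
4 | but-2-ynoic acid | CC#CC(=O)O | starting material
5 | benzyl 4-(but-2-ynoyloxy)-2-hydroxy-3,6-dimethylbenzoate | CC#CC(=O)Oc1cc(C)c(C(=O)OCc2ccccc2)c(O)c1C | intermediate
6 | dibenzyl malonate | O=C(CC(=O)OCc1ccccc1)OCc1ccccc1 | starting material
7 | dibenzyl 2-acetylmalonate | CC(=O)C(C(=O)OCc1ccccc1)C(=O)OCc1ccccc1 | intermediate
8 | dibenzyl 2-(1-methoxyethylidene)malonate | COC(C)=C(C(=O)OCc1ccccc1)C(=O)OCc1ccccc1 | intermediate
9 | benzyl 2-[benzyloxy(trimethylsilyloxy)methylidene]-3-methoxybut-3-enoate (E/Z unspecified) | C=C(OC)C(C(=O)OCc1ccccc1)=C(OCc1ccccc1)O[Si](C)(C)C | intermediate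
10 | dibenzyl squamatate | COc1cc(C)c(C(=O)Oc2cc(C)c(C(=O)OCc3ccccc3)c(O)c2C)c(O)c1C(=O)OCc1ccccc1 | intermediate
11 | squamatic acid | COc1cc(C)c(C(=O)Oc2cc(C)c(C(=O)O)c(O)c2C)c(O)c1C(=O)O | target

## Summary

**Total steps:** 8. **Longest linear sequence:** 5 (steps 1, 2, 3, 7, 8; the diene branch 4, 5, 6, 7, 8 is also 5).

**Three steps most likely to fail:**

1. **Step 7 (proposed new benzannulation).** Risks: the 2-ester lowers the diene HOMO, the β-methyl slows the ynoate, and the silyl diene may be protonated before it reacts. Fallback (known chemistry): drop ring construction and form the depside by classical acylation. Couple preformed 3-formyl-2-hydroxy-4-methoxy-6-methylbenzoic acid (from an everninate ester by ortho-formylation and ester cleavage) with 3 using TFAA in toluene, oxidise the aldehyde to the acid (NaClO2, NaH2PO4, 2-methyl-2-butene), then hydrogenolyse the benzyl ester.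

2. **Step 6 (push–pull silyl diene).** Risks: LDA may add to the β-methoxy alkylidene malonate with loss of methoxide, the enolate may C-silylate, or the diene may not survive isolation. Fallback: use the simpler, well-behaved diene from benzyl 3-methoxybut-2-enoate (1-benzyloxy-3-methoxy-1-trimethylsilyloxybuta-1,3-diene) in the benzannulation with 5. Then add the missing C3 carboxyl afterwards by phenol-directed ortho-formylation (MgCl2, Et3N, paraformaldehyde), which can only hit ring A because the B-ring OH has both ortho positions blocked, followed by chlorite oxidation.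

3. **Step 1 (Kolbe–Schmitt).** Risks: variable conversion and easy decarboxylation of 2 on work-up. Fallback: avoid C–H carboxylation altogether by starting from commercial methyl 2,4-dihydroxy-3,6-dimethylbenzoate and cleaving the hindered methyl ester through the acylium pathway (cold conc. H2SO4, then ice) to give 2, or purchase 2 directly.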